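**Retrosynthetic overview**
- Key disconnection: the pyran O1–C2 bond, ArO–C(CH3)2. The chromene goes back to a 5-bromo-2,4-dihydroxybenzophenone plus isoprene, and the ring closes by C–O bond formation at the tertiary end of a π-allyl palladium unit.
- The ring A prenyl group goes back by a retro-[3,3] shift to the 3'-O-(1,1-dimethylallyl) ether. That C–O bond is made by palladium-catalysed allylic etherification.
- The diaryl ketone goes back to Friedel–Crafts acylation of 4-bromoresorcinol with 3-hydroxybenzoic acid.
- Ring order: both benzene rings are bought. The pyran ring is the only ring made (step 2), and it is closed before ring A is prenylated so that it also masks the acidic 4-OH.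

Assumption: cudraphenone A has no stereocentre and no stereogenic double bond, so it is achiral and no enantiocontrol is needed. The one transient stereocentre, in a dihydrobenzofuran that is not isolated, is racemic and is erased in the same flask.

**Step 1**
Reactants: 1 4-bromoresorcinol; 2 3-hydroxybenzoic acid
Product: 3 (5-bromo-2,4-dihydroxyphenyl)(3-hydroxyphenyl)methanone
Conditions: BF3·OEt2 (solvent), 90 °C; then aq NaOAc, 60 °C
Reagents that add atoms: none
Why: Friedel–Crafts (Nencki-type) acylation in which BF3 activates the acid (any aryl ester formed undergoes a Fries shift), attack occurs at C6 of 1, the only unhindered carbon ortho/para to both OH groups, and the BF2-chelated o-hydroxy ketone resists a second acylation; no stereocentre is formed.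

**Step 2**
Reactants: 3 (5-bromo-2,4-dihydroxyphenyl)(3-hydroxyphenyl)methanone; 4 isoprene
Product: 7 (7-hydroxy-2,2-dimethyl-2H-chromen-6-yl)(3-hydroxyphenyl)methanone, via isopropenyl-dihydrobenzofuran ketone 5 (not isolated), via dienylphenol ketone 6 (not isolated)
Conditions: Pd(OAc)2 (5 mol%), Xantphos (6 mol%), KOPiv (1.5 equiv), isoprene (5 equiv), 1,4-dioxane, 110 °C, sealed tube
Reagents that add atoms: none
Why: Proposed new method: a migratory oxa-annulation whose ring-closing event is C–O bond formation at the tertiary carbon; oxidative addition of the C–Br bond to zerovalent palladium and carbopalladation of the vinyl terminus of isoprene give a π-allyl complex that first closes kinetically to dihydrobenzofuran 5 (the known outcome); because the leaving group is a para-acyl phenoxide (pKa about 7.5) and Xantphos should keep ionisation of the allyl aryl ether reversible at 110 °C, the π-allyl complex is regenerated and loses a benzylic β-hydrogen to give diene 6 and a palladium hydride kept alive by the pivalate/pivalic acid buffer; the hydride (or the acid itself) re-adds at the terminal CH2 to give the 1-aryl-3,3-dimethylallyl complex, which after π–σ–π syn–anti isomerisation is attacked by the ortho OH at the CMe2 terminus, the only terminus that gives a viable ring; 5, 6 and 7 are isomers and the conjugated chromene 7 should be the thermodynamic sink, with thermal [1,7]-H shift/oxa-6π closure of 6 as a second exit to 7; the chelating ligand suppresses diene telomerisation, and addition of the 3'-OH to isoprene is reversible and entropically disfavoured at this temperature; closest known reaction types are the Larock-type heteroannulation of 1,3-dienes with o-halophenols and palladium-hydride hydroalkoxylation of 1,3-dienes; no stereocentre remains.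

**Step 3**
Reactants: 7 (7-hydroxy-2,2-dimethyl-2H-chromen-6-yl)(3-hydroxyphenyl)methanone; 8 2-methylbut-3-en-2-ol
Product: 10 (7-hydroxy-2,2-dimethyl-2H-chromen-6-yl){3-[(2-methylbut-3-en-2-yl)oxy]phenyl}methanone, via methyl tert-prenyl carbonate 9 (not isolated)
Conditions: 8 (1.6 equiv), n-BuLi (1.5 equiv), THF, −78 °C; ClCO2Me (1.5 equiv), −78 °C → rt; then 7, Pd(PPh3)4 (3 mol%), 0 °C → rt
Reagents that add atoms: none
Why: Tsuji–Trost-type decarboxylative allylic etherification in which zerovalent palladium ionises 9 to the 1,1-dimethyl-π-allyl complex, CO2 and methoxide, the methoxide deprotonates the free and more acidic 3'-OH (the 7-OH is hydrogen-bonded to the ketone and stays untouched), and the phenoxide attacks the more substituted allyl terminus under kinetic control at low temperature, as is well precedented for reverse-prenyl aryl ethers; no stereocentre is formed.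

**Step 4**
Reactants: 10 (7-hydroxy-2,2-dimethyl-2H-chromen-6-yl){3-[(2-methylbut-3-en-2-yl)oxy]phenyl}methanone
Product: 11 cudraphenone A [(7-hydroxy-2,2-dimethyl-2H-chromen-6-yl)(3-hydroxy-2-prenylphenyl)methanone]
Conditions: N,N-diethylaniline, 130 °C
Reagents that add atoms: none
Why: Aromatic Claisen rearrangement in which the [3,3] shift, accelerated by the gem-dimethyl group, bonds the CH2 terminus to an ortho carbon and so turns the reverse-prenyl ether into a normal prenyl group, the meta-acyl substituent biases migration to the flanked C2' (1,2,3-pattern) over C4', enolisation restores the phenol, the basic solvent blocks acid-catalysed chroman formation, and the minor 4'-prenyl isomer is removed by chromatography; no stereocentre is formed.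

**Compound list**
1 | 4-bromoresorcinol (4-bromobenzene-1,3-diol) | Oc1ccc(Br)c(O)c1 | starting material
2 | 3-hydroxybenzoic acid | OC(=O)c1cccc(O)c1 | starting material
3 | (5-bromo-2,4-dihydroxyphenyl)(3-hydroxyphenyl)methanone | O=C(c1cccc(O)c1)c1cc(Br)c(O)cc1O | intermediate
4 | isoprene (2-methylbuta-1,3-diene) | C=CC(C)=C | starting material
5 | racemic [6-hydroxy-2-(prop-1-en-2-yl)-2,3-dihydro-1-benzofuran-5-yl](3-hydroxyphenyl)methanone | CC(=C)C1Cc2cc(C(=O)c3cccc(O)c3)c(O)cc2O1 | intermediate
6 | (E)-[2,4-dihydroxy-5-(3-methylbuta-1,3-dien-1-yl)phenyl](3-hydroxyphenyl)methanone | CC(=C)/C=C/c1cc(C(=O)c2cccc(O)c2)c(O)cc1O | intermediate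
7 | (7-hydroxy-2,2-dimethyl-2H-chromen-6-yl)(3-hydroxyphenyl)methanone | CC1(C)C=Cc2cc(C(=O)c3cccc(O)c3)c(O)cc2O1 | intermediate
8 | 2-methylbut-3-en-2-ol | CC(C)(O)C=C | starting material
9 | methyl 2-methylbut-3-en-2-yl carbonate | COC(=O)OC(C)(C)C=C | intermediate
10 | (7-hydroxy-2,2-dimethyl-2H-chromen-6-yl){3-[(2-methylbut-3-en-2-yl)oxy]phenyl}methanone | C=CC(C)(C)Oc1cccc(c1)C(=O)c1cc2C=CC(C)(C)Oc2cc1O | intermediate
11 | cudraphenone A, (7-hydroxy-2,2-dimethyl-2H-chromen-6-yl)[3-hydroxy-2-(3-methylbut-2-en-1-yl)phenyl]methanone | CC(C)=CCc1c(O)cccc1C(=O)c1cc2c(cc1O)OC(C)(C)C=C2 | target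

**Step count**
- Total step count: 4.
- Longest linear sequence: 4 steps (1 → 3 → 7 → 10 → 11).

**Steps most likely to fail**

Step 2 (the proposed new step). The reaction may stop at dihydrobenzofuran 5. It may also give isomers from arylation at the other isoprene terminus, or lose bromine to the palladium hydride.

The fallback uses known chemistry. It sets out from 3, with 8 as the C5 partner, and comes back at 7. A Heck reaction of 3 with 8 (Pd(OAc)2, P(o-tol)3, NaOAc, DMF, 110 °C) gives (E)-[2,4-dihydroxy-5-(3-hydroxy-3-methylbut-1-en-1-yl)phenyl](3-hydroxyphenyl)methanone F1. Catalytic p-TsOH in toluene at 70 °C then ionises the tertiary allylic alcohol. The resulting allyl cation/o-quinone methide loses its alkene geometry and closes through the ortho OH to chromene 7.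

Step 4. Ring A is electron-poor and twisted out of conjugation with the ketone. The tertiary ether may therefore lose isoprene and fall back to 7 faster than it rearranges, and the C2'/C4' ratio may be modest.

The fallback sets out from 7 and comes back at 11. It replaces the reverse-prenyl Claisen with an allyl Claisen followed by olefin metathesis.
- Allyl bromide (C=CCBr) and K2CO3 in acetone alkylate only the non-chelated 3'-OH to give [3-(allyloxy)phenyl](7-hydroxy-2,2-dimethyl-2H-chromen-6-yl)methanone F2. This ether cannot eliminate.
- Heating in N,N-diethylaniline at 190 °C gives (2-allyl-3-hydroxyphenyl)(7-hydroxy-2,2-dimethyl-2H-chromen-6-yl)methanone F3. This follows the best-documented 1,2,3-preference of meta-acyl allyl ethers, and the 4'-isomer is separated here.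
- Cross-metathesis of F3 with excess 2-methylbut-2-ene (CC=C(C)C) and second-generation Grubbs catalyst in CH2Cl2 at 40 °C converts allyl into prenyl. The hindered chromene alkene is left alone, and the product is 11.

Step 1. In hot BF3·OEt2 the activated C–Br bond of 1 may undergo protodebromination or bromine scrambling.

The fallback acylates first and halogenates afterwards. It sets out from 2 and comes back at 3. Acid 2 and resorcinol (Oc1cccc(O)c1, commercial) in BF3·OEt2 at 90 °C give (2,4-dihydroxyphenyl)(3-hydroxyphenyl)methanone F4. N-Bromosuccinimide (1.0 equiv, MeCN, 0 °C) then brominates C5, which is ortho to the 4-OH, para to the 2-OH and less hindered than C3. This gives 3.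

**Further compounds**
F1 | step 2 | (E)-[2,4-dihydroxy-5-(3-hydroxy-3-methylbut-1-en-1-yl)phenyl](3-hydroxyphenyl)methanone | CC(C)(O)/C=C/c1cc(C(=O)c2cccc(O)c2)c(O)cc1O
F2 | step 4 | [3-(allyloxy)phenyl](7-hydroxy-2,2-dimethyl-2H-chromen-6-yl)methanone | C=CCOc1cccc(c1)C(=O)c1cc2C=CC(C)(C)Oc2cc1O
F3 | step 4 | (2-allyl-3-hydroxyphenyl)(7-hydroxy-2,2-dimethyl-2H-chromen-6-yl)methanone | C=CCc1c(O)cccc1C(=O)c1cc2C=CC(C)(C)Oc2cc1O
F4 | step 1 | (2,4-dihydroxyphenyl)(3-hydroxyphenyl)methanone | O=C(c1cccc(O)c1)c1ccc(O)cc1O
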